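**Plan**
- Retrosynthesis: the aryl acetate and the acid are adjusted last, and C3=CMe2 is traced back to a spiro β-lactone (loss of CO2). The C1–C2 and C3–C4 bonds of ring A are then cut together as a [4+2] cycloaddition, giving a trans-fused silyloxy diene on ring B and 4,4-dimethyl-3-methylideneoxetan-2-one as an activated 1,1-dimethylallene equivalent.
- Enabling feature: in ring A (C1–C2–C3–C4–C5–C10), C1 and C4 are 1,4-related, each sits next to an sp3 ring-fusion carbon (C10, C5), and C4 carries a carbon chain. Ring A can therefore be closed as a bicyclo[2.2.2]octene whose third bridge Ca=Cb is cut afterwards: Cb stays on C4 as the first chain carbon and Ca leaves C1 as CO2.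
- Forward order: ring B (cyclohexanone with C5, then C8 and C9), then the temporary ring C1–Ca–Cb–C4–C5–C10 (aldol closure, Li/NH3), then the Diels–Alder reaction that closes ring A, then bridge cleavage, chain extension, two decarboxylations and unveiling of the arene.
- Stereochemistry: C5 from a chiral-imine Michael addition, C8 from a catalyst-controlled conjugate methylation, C9 by enolate methylation anti to the C8 methyl, C10 by dissolving-metal reduction (trans fusion), C4 by cycloaddition on the face anti to the angular methyl.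

Key step: step 14

Remark: locants C1–C10 are those of the target decalin (C5 and C10 ring fusion, C5 angular methyl, C9 arylmethyl and methyl, C8 methyl, C4 acid chain, C3 isopropylidene). Ca and Cb are the two extra carbons of the temporary ring. α is the face of the C5 methyl, β that of H-10. Ar = 2,5-dimethoxy-3-methylphenyl. Both C3 epimers of 25 serve equally; one is drawn.

**Route**

Step 1
Reactants: 1 2,6-dimethylbenzene-1,4-diol
Product: 2 2,5-dimethoxy-1,3-dimethylbenzene
Conditions: MeI, K2CO3, acetone, reflux, N2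
Reagents that add atoms: iodomethane, CI
Why: Williamson ether synthesis on both phenols; no stereocentre is involved.

Step 2
Reactants: 2 2,5-dimethoxy-1,3-dimethylbenzene
Product: 3 1-(bromomethyl)-2,5-dimethoxy-3-methylbenzene
Conditions: N-bromosuccinimide (1.0 equiv), AIBN (cat.), PhCF3, reflux, hv
Reagents that add atoms: N-bromosuccinimide, O=C1CCC(=O)N1Br
Why: Wohl–Ziegler benzylic bromination; the two methyl groups are equivalent, and radical conditions in a non-polar solvent should favour the side chain over the ring.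

Step 3
Reactants: 4 2-methylcyclohexan-1-one (racemic); 5 but-3-en-2-one
Product: 8 (S)-2-methyl-2-(3-oxobutyl)cyclohexan-1-one, via phenylethyl imine 6 (not isolated), via Michael adduct imine 7 (not isolated)
Conditions: (R)-1-phenylethylamine, TsOH (cat.), toluene, reflux (Dean–Stark); then 5, THF, 40 °C; then 10% aq. AcOH, rt
Reagents that add atoms: water, O
Why: Asymmetric Michael addition of a chiral imine: the more substituted secondary enamine tautomer adds to the enone in a compact aza-ene-like transition state on the face away from the phenyl group, which should set the quaternary C5 as S from either enantiomer of 4.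

Step 4
Reactants: 8 (S)-2-methyl-2-(3-oxobutyl)cyclohexan-1-one
Product: 9 (S)-2-methyl-2-[2-(2-methyl-1,3-dioxolan-2-yl)ethyl]cyclohexan-1-one
Conditions: 2-ethyl-2-methyl-1,3-dioxolane, TsOH (cat.), rt
Reagents that add atoms: 2-ethyl-2-methyl-1,3-dioxolane, CCC1(C)OCCO1
Why: Acid-catalysed transketalisation protects the unhindered methyl ketone and leaves the ring ketone next to the quaternary carbon.

Step 5
Reactants: 9 (S)-2-methyl-2-[2-(2-methyl-1,3-dioxolan-2-yl)ethyl]cyclohexan-1-one
Product: 10 (S)-6-methyl-6-[2-(2-methyl-1,3-dioxolan-2-yl)ethyl]cyclohex-2-en-1-one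
Conditions: IBX (2-iodoxybenzoic acid), DMSO/fluorobenzene, 65 °C
Reagents that add atoms: none
Why: IBX dehydrogenation of a ketone to the enone; only C9 carries α-hydrogens, so the double bond can form only between C8 and C9.

Step 6
Reactants: 10 (S)-6-methyl-6-[2-(2-methyl-1,3-dioxolan-2-yl)ethyl]cyclohex-2-en-1-one; 3 1-(bromomethyl)-2,5-dimethoxy-3-methylbenzene
Product: 12 (2R,3S,6S)-2-[(2,5-dimethoxy-3-methylphenyl)methyl]-3,6-dimethyl-6-[2-(2-methyl-1,3-dioxolan-2-yl)ethyl]cyclohexan-1-one, via methylzinc enolate 11 (not isolated)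
Conditions: Cu(OTf)2 (2 mol %), O,O'-[(S)-1,1'-binaphthyl-2,2'-diyl] N,N-bis[(R)-1-phenylethyl]phosphoramidite (4 mol %), Me2Zn, toluene, −30 °C; then 3, HMPA, 0 °C to rt
Reagents that add atoms: dimethylzinc, C[Zn]C
Why: Copper-catalysed asymmetric conjugate addition should set C8 as S under catalyst control (ligand sense taken from cyclohex-2-enone, the remote C5 centre should exert little bias), and the zinc enolate is C-benzylated trans to the new methyl group.

Step 7
Reactants: 12 (2R,3S,6S)-benzyl ketone
Product: 14 (2S,3S,6S)-2-[(2,5-dimethoxy-3-methylphenyl)methyl]-2,3,6-trimethyl-6-[2-(2-methyl-1,3-dioxolan-2-yl)ethyl]cyclohexan-1-one, via lithium enolate 13 (not isolated)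
Conditions: LiN(i-Pr)2, THF, −78 to 0 °C; then MeI, DMPU, −78 to −20 °C
Reagents that add atoms: iodomethane, CI
Why: Enolate alkylation: C9 is the only enolisable carbon and MeI should enter anti to the adjacent C8 methyl group (2,3-trans alkylation), which places the C9 methyl cis to the C5 methyl and the arylmethyl group cis to the C8 methyl.

Step 8
Reactants: 14 (2S,3S,6S)-ketal ketone
Product: 16 (4aS,7S,8S)-8-[(2,5-dimethoxy-3-methylphenyl)methyl]-4a,7,8-trimethyl-4,4a,5,6,7,8-hexahydronaphthalen-2(3H)-one, via diketone 15 (not isolated)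
Conditions: TsOH·H2O (cat.), acetone/H2O, 50 °C; then KOH (cat.), MeOH, 65 °C
Reagents that add atoms: water, O
Why: Ketal hydrolysis followed by intramolecular aldol condensation (the ring-closing half of a Robinson annulation), in which only the methyl carbon of the side-chain ketone can reach C10 in a six-membered ring; no stereocentre is formed.

Step 9
Reactants: 16 octalone
Product: 17 (4aS,7S,8S,8aS)-8-[(2,5-dimethoxy-3-methylphenyl)methyl]-4a,7,8-trimethyl-3,4,4a,5,6,7,8,8a-octahydronaphthalen-2(1H)-one
Conditions: Li, NH3(l), THF, t-BuOH (1 equiv), −78 °C; then NH4Cl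
Reagents that add atoms: none
Why: Dissolving-metal reduction of the enone: axial protonation of the β-carbanion at C10 anti to the angular methyl should give the trans-fused decalone, as for 4a-methyloctalones.

Step 10
Reactants: 17 trans-decalone
Product: 19 (4aS,7S,8S,8aR)-8-[(2,5-dimethoxy-3-methylphenyl)methyl]-4a,7,8-trimethyl-4a,5,6,7,8,8a-hexahydronaphthalen-2(1H)-one, via lithium enolate 18 (not isolated)
Conditions: LiN(i-Pr)2, THF, −78 °C; then PhS(Cl)=N-t-Bu, −78 °C
Reagents that add atoms: none
Why: Kinetic enolisation of the trans-fused 2-decalone toward Cb (the less hindered side, as in 5α-3-ketosteroids) and one-pot dehydrogenation by the sulfinimidoyl chloride (sulfur transfer to Cb, then syn elimination) should give the Cb=C4 enone.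

Step 11
Reactants: 19 enone
Product: 20 silyloxy diene (tert-butyldimethylsilyl dienol ether of 19)
Conditions: t-BuMe2SiOTf, Et3N, CH2Cl2, 0 °C
Reagents that add atoms: tert-butyldimethylsilyl trifluoromethanesulfonate, CC(C)(C)[Si](C)(C)OS(=O)(=O)C(F)(F)F
Why: Soft enolisation and O-silylation: C5 is quaternary, so only the C1 hydrogens can be lost and the cross-conjugated diene C1=Ca(OSi)–Cb=C4 should form regiospecifically.

Step 12
Reactants: 21 2,3-dimethylbut-2-enoic acid
Product: 23 3-hydroxy-3-methyl-2-methylidenebutanoic acid, via allylic hydroperoxide 22 (not isolated)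
Conditions: O2, tetraphenylporphyrin (cat.), hv, CH2Cl2, 0 °C; then PPh3, 0 °C
Reagents that add atoms: dioxygen, O=O
Why: Schenck ene reaction of singlet oxygen, which takes the hydrogen from the methyl group geminal to the carboxyl group, followed by phosphine reduction of the hydroperoxide.

Step 13
Reactants: 23 3-hydroxy-3-methyl-2-methylidenebutanoic acid
Product: 24 4,4-dimethyl-3-methylideneoxetan-2-one
Conditions: PhSO2Cl, pyridine, 0 °C
Reagents that add atoms: none
Why: β-Lactonisation of a β-hydroxy acid by carboxyl activation as the mixed sulfonic anhydride and attack of the tertiary hydroxyl group.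

Step 14
Reactants: 20 silyloxy diene; 24 4,4-dimethyl-3-methylideneoxetan-2-one
Product: 25 spiro-β-lactone bicyclo[2.2.2]octene adduct
Conditions: toluene, 2,6-di-tert-butyl-4-methylphenol (cat.), 90 °C, sealed tube
Reagents that add atoms: none
Why: This is a normal-demand Diels–Alder reaction in which the silyloxy diene C1=Ca(OSi)–Cb=C4 adds across the strained, acrylate-like exocyclic C=C bond of lactone 24, C1–C2 bonding running ahead of C3–C4. The closest known reaction type is the cycloaddition of α-methylene β-lactones to 1,3-dienes, where the lactone serves as an allene equivalent. Ring A (C1–C2–C3–C4–C5–C10) is closed by the suprafacial [4+2] union of C1/C4 with C2/C3, which at the same time makes a bicyclo[2.2.2]octene whose third bridge is Ca=Cb. C4 (and the transient stereocentre C1) should be set by approach to the β face of the diene, anti to the pseudoaxial C5 methyl and the axial C9 methyl, which puts the future chain carbon Cb cis to the C5 methyl; the spiro centre C3 is of no consequence because it becomes sp2 in step 19. The step needs "para" regioselectivity (CH2 to C1, spiro carbon to C4), secured by the 2-silyloxy group that makes C1 the nucleophilic terminus, and β-face selectivity, secured by the two α-methyl groups. The lactone carbonyl activates the dienophile, and the ring is kept as a mask of the isopropylidene until step 19.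

Step 15
Reactants: 25 Diels–Alder adduct
Product: 26 C1-carboxy C4-formyl spiro-lactone
Conditions: O3, CH2Cl2, −78 °C (dye end point); then Me2S, −78 °C to rt; aqueous work-up
Reagents that add atoms: ozone, [O-][O+]=O
Why: Ozonolysis of the silyl enol ether, the most electron-rich π bond and the only C=C bond outside the arene, should cleave Ca=Cb to the Ca silyl ester (acid after work-up) and the Cb aldehyde with the configuration at C4 untouched.

Step 16
Reactants: 26 formyl acid
Product: 27 E-enoate acid
Conditions: (MeO)2P(O)CH2CO2Me, LiCl, DBU, MeCN, 0 °C to rt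
Reagents that add atoms: trimethyl phosphonoacetate, COC(=O)CP(=O)(OC)OC
Why: Horner–Wadsworth–Emmons olefination under Masamune–Roush conditions, mild enough for the β-lactone and the C4 stereocentre, should give the E-enoate and complete the three-carbon chain.

Step 17
Reactants: 27 E-enoate acid
Product: 28 saturated ester acid
Conditions: H2 (1 atm), Pd/C, EtOAc, rt
Reagents that add atoms: none
Why: Catalytic hydrogenation of the only alkene present; the isopropylidene is still masked as the β-lactone, so no chemoselectivity is needed.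

Step 18
Reactants: 28 saturated ester acid
Product: 30 spiro-lactone methyl ester, via thiohydroxamate ester 29 (not isolated)
Conditions: N-hydroxypyridine-2-thione, DCC, DMAP (cat.), CH2Cl2, 0 °C, dark; then t-BuSH, hv (visible), rt
Reagents that add atoms: none
Why: Barton reductive decarboxylation: the thiohydroxamate ester fragments to the secondary C1 radical, which abstracts hydrogen from the thiol, so that Ca leaves as CO2.

Step 19
Reactants: 30 spiro-lactone methyl ester
Product: 31 isopropylidene methyl ester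
Conditions: 2,4,6-collidine, 165 °C
Reagents that add atoms: none
Why: Thermal [2+2] cycloreversion of the β-lactone with loss of CO2 should deliver the tetrasubstituted C3=CMe2 bond regiospecifically.

Step 20
Reactants: 31 isopropylidene methyl ester
Product: 32 isopropylidene acid
Conditions: LiOH, THF/MeOH/H2O, rt; then 1 M HCl to pH 3, 0 °C
Reagents that add atoms: lithium hydroxide, [Li+].[OH-]
Why: Saponification of the unhindered primary methyl ester.

Step 21
Reactants: 32 isopropylidene acid
Product: 33 quinone acid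
Conditions: (NH4)2Ce(NO3)6, MeCN/H2O, 0 °C
Reagents that add atoms: water, O
Why: Oxidative demethylation of the 1,4-dimethoxyarene to the p-quinone, which should be faster than oxidation of the tetrasubstituted alkene.

Step 22
Reactants: 33 quinone acid
Product: 35 target CNP0144688.1, via hydroquinone 34 (not isolated)
Conditions: Na2S2O4, THF/H2O, rt; then Ac2O (1.1 equiv), pyridine, CH2Cl2, 0 °C
Reagents that add atoms: acetic anhydride, CC(=O)OC(C)=O
Why: Dithionite reduction to the hydroquinone and acylation of the less hindered phenol (the other hydroxyl is flanked by the methyl and the bulky CH2 group); a mixed anhydride of the acid, if formed, is hydrolysed on aqueous work-up.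

**Compound list**

1 | 2,6-dimethylbenzene-1,4-diol | Cc1cc(O)cc(C)c1O | starting material
2 | 2,5-dimethoxy-1,3-dimethylbenzene | COc1cc(C)c(OC)c(C)c1 | intermediate
3 | 1-(bromomethyl)-2,5-dimethoxy-3-methylbenzene | COc1cc(C)c(OC)c(CBr)c1 | intermediate
4 | 2-methylcyclohexan-1-one (racemic) | CC1CCCCC1=O | starting material
5 | but-3-en-2-one | CC(=O)C=C | starting material
6 | N-[(R)-1-phenylethyl]-2-methylcyclohexan-1-imine | CC1CCCCC1=N[C@H](C)c1ccccc1 | intermediate (not isolated)
7 | N-[(R)-1-phenylethyl]imine of (S)-2-methyl-2-(3-oxobutyl)cyclohexan-1-one | CC(=O)CC[C@]1(C)CCCCC1=N[C@H](C)c1ccccc1 | intermediate (not isolated)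
8 | (S)-2-methyl-2-(3-oxobutyl)cyclohexan-1-one | CC(=O)CC[C@]1(C)CCCCC1=O | intermediate
9 | (S)-2-methyl-2-[2-(2-methyl-1,3-dioxolan-2-yl)ethyl]cyclohexan-1-one | CC1(CC[C@]2(C)CCCCC2=O)OCCO1 | intermediate
10 | (S)-6-methyl-6-[2-(2-methyl-1,3-dioxolan-2-yl)ethyl]cyclohex-2-en-1-one | CC1(CC[C@]2(C)CCC=CC2=O)OCCO1 | intermediate
11 | methylzinc enolate (C9=C10) of (3S,6S)-3,6-dimethyl-6-[2-(2-methyl-1,3-dioxolan-2-yl)ethyl]cyclohexan-1-one | CC1(CC[C@]2(C)CC[C@H](C)C=C2O[Zn]C)OCCO1 | intermediate (not isolated)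
12 | (2R,3S,6S)-2-[(2,5-dimethoxy-3-methylphenyl)methyl]-3,6-dimethyl-6-[2-(2-methyl-1,3-dioxolan-2-yl)ethyl]cyclohexan-1-one | CC1(CC[C@]2(C)CC[C@H](C)[C@@H](Cc3cc(OC)cc(C)c3OC)C2=O)OCCO1 | intermediate
13 | lithium enolate (C9=C10) of 12 | CC1(CC[C@]2(C)CC[C@H](C)C(Cc3cc(OC)cc(C)c3OC)=C2O[Li])OCCO1 | intermediate (not isolated)
14 | (2S,3S,6S)-2-[(2,5-dimethoxy-3-methylphenyl)methyl]-2,3,6-trimethyl-6-[2-(2-methyl-1,3-dioxolan-2-yl)ethyl]cyclohexan-1-one | CC1(CC[C@]2(C)CC[C@H](C)[C@](C)(Cc3cc(OC)cc(C)c3OC)C2=O)OCCO1 | intermediate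
15 | (2S,3S,6S)-2-[(2,5-dimethoxy-3-methylphenyl)methyl]-2,3,6-trimethyl-6-(3-oxobutyl)cyclohexan-1-one | CC(=O)CC[C@]1(C)CC[C@H](C)[C@](C)(Cc2cc(OC)cc(C)c2OC)C1=O | intermediate (not isolated)
16 | (4aS,7S,8S)-8-[(2,5-dimethoxy-3-methylphenyl)methyl]-4a,7,8-trimethyl-4,4a,5,6,7,8-hexahydronaphthalen-2(3H)-one (C1=C10 enone) | COc1cc(C)c(OC)c(C[C@]2(C)C3=CC(=O)CC[C@]3(C)CC[C@@H]2C)c1 | intermediate
17 | (4aS,7S,8S,8aS)-8-[(2,5-dimethoxy-3-methylphenyl)methyl]-4a,7,8-trimethyl-3,4,4a,5,6,7,8,8a-octahydronaphthalen-2(1H)-one (trans-fused; 5α-Me, 10β-H, 9α-Me, 9β-CH2Ar, 8β-Me) | COc1cc(C)c(OC)c(C[C@]2(C)[C@H]3CC(=O)CC[C@]3(C)CC[C@@H]2C)c1 | intermediate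
18 | lithium enolate (Ca=Cb) of 17 | COc1cc(C)c(OC)c(C[C@]2(C)[C@H]3CC(O[Li])=CC[C@]3(C)CC[C@@H]2C)c1 | intermediate (not isolated)
19 | (4aS,7S,8S,8aR)-8-[(2,5-dimethoxy-3-methylphenyl)methyl]-4a,7,8-trimethyl-4a,5,6,7,8,8a-hexahydronaphthalen-2(1H)-one (Cb=C4 enone, trans-fused) | COc1cc(C)c(OC)c(C[C@]2(C)[C@H]3CC(=O)C=C[C@]3(C)CC[C@@H]2C)c1 | intermediate
20 | tert-butyldimethylsilyl dienol ether of 19 (diene C1=Ca(OSi)–Cb=C4; ring B as in 17) | COc1cc(C)c(OC)c(C[C@]2(C)[C@H]3C=C(O[Si](C)(C)C(C)(C)C)C=C[C@]3(C)CC[C@@H]2C)c1 | intermediate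
21 | 2,3-dimethylbut-2-enoic acid | CC(C)=C(C)C(=O)O | starting material
22 | 3-hydroperoxy-3-methyl-2-methylidenebutanoic acid | C=C(C(=O)O)C(C)(C)OO | intermediate (not isolated)
23 | 3-hydroxy-3-methyl-2-methylidenebutanoic acid | C=C(C(=O)O)C(C)(C)O | intermediate
24 | 4,4-dimethyl-3-methylideneoxetan-2-one | C=C1C(=O)OC1(C)C | intermediate
25 | Diels–Alder adduct: ring A closed as a bicyclo[2.2.2]octene with bridges C2–C3, C10–C5 and Ca(OSi)=Cb; new bonds C1–C2 and C3–C4 on the β face; C3 is the spiro carbon of the 4,4-dimethyl β-lactone (drawn with the lactone CMe2 syn to the enol ether bridge); ring B as in 17 | COc1cc(C)c(OC)c(C[C@]2(C)[C@H]3[C@@H]4C[C@]5(C(=O)OC5(C)C)[C@@H](C=C4O[Si](C)(C)C(C)(C)C)[C@]3(C)CC[C@@H]2C)c1 | intermediate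
26 | formyl acid: decalin with 1α-CO2H, 4α-CHO (cis to the C5 methyl) and the spiro β-lactone at C3; ring B as in 17 | COc1cc(C)c(OC)c(C[C@]2(C)[C@H]3[C@@H](C(=O)O)C[C@]4(C(=O)OC4(C)C)[C@@H](C=O)[C@]3(C)CC[C@@H]2C)c1 | intermediate
27 | E-enoate acid: as 26 with 4α-[(E)-2-(methoxycarbonyl)ethenyl] in place of CHO | COc1cc(C)c(OC)c(C[C@]2(C)[C@H]3[C@@H](C(=O)O)C[C@]4(C(=O)OC4(C)C)[C@@H](/C=C/C(=O)OC)[C@]3(C)CC[C@@H]2C)c1 | intermediate
28 | saturated ester acid: as 27 with 4α-[2-(methoxycarbonyl)ethyl] | COc1cc(C)c(OC)c(C[C@]2(C)[C@H]3[C@@H](C(=O)O)C[C@]4(C(=O)OC4(C)C)[C@@H](CCC(=O)OC)[C@]3(C)CC[C@@H]2C)c1 | intermediate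
29 | 2-thioxopyridin-1(2H)-yl ester of the C1 acid of 28 | COc1cc(C)c(OC)c(C[C@]2(C)[C@H]3[C@@H](C(=O)ON5C=CC=CC5=S)C[C@]4(C(=O)OC4(C)C)[C@@H](CCC(=O)OC)[C@]3(C)CC[C@@H]2C)c1 | intermediate (not isolated)
30 | spiro-lactone methyl ester: as 28 with C1 = CH2 | COc1cc(C)c(OC)c(C[C@]2(C)[C@H]3CC[C@]4(C(=O)OC4(C)C)[C@@H](CCC(=O)OC)[C@]3(C)CC[C@@H]2C)c1 | intermediate
31 | methyl 3-{(4S,5R,8S,9S,10R)-9-[(2,5-dimethoxy-3-methylphenyl)methyl]-5,8,9-trimethyl-3-(propan-2-ylidene)decalin-4-yl}propanoate (locants of the remark) | COc1cc(C)c(OC)c(C[C@]2(C)[C@H]3CCC(=C(C)C)[C@@H](CCC(=O)OC)[C@]3(C)CC[C@@H]2C)c1 | intermediate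
32 | the corresponding propanoic acid | COc1cc(C)c(OC)c(C[C@]2(C)[C@H]3CCC(=C(C)C)[C@@H](CCC(=O)O)[C@]3(C)CC[C@@H]2C)c1 | intermediate
33 | 2-methyl-6-(decalinylmethyl)-1,4-benzoquinone acid | CC1=CC(=O)C=C(C[C@]2(C)[C@H]3CCC(=C(C)C)[C@@H](CCC(=O)O)[C@]3(C)CC[C@@H]2C)C1=O | intermediate
34 | the corresponding hydroquinone | Cc1cc(O)cc(C[C@]2(C)[C@H]3CCC(=C(C)C)[C@@H](CCC(=O)O)[C@]3(C)CC[C@@H]2C)c1O | intermediate (not isolated)
35 | CNP0144688.1: 3-{(4S,5R,8S,9S,10R)-9-[(5-acetoxy-2-hydroxy-3-methylphenyl)methyl]-5,8,9-trimethyl-3-(propan-2-ylidene)decalin-4-yl}propanoic acid (locants of the remark) | CC(=O)Oc1cc(C)c(O)c(C[C@]2(C)[C@H]3CCC(=C(C)C)[C@@H](CCC(=O)O)[C@]3(C)CC[C@@H]2C)c1 | target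

**Step count and risks**

Total step count: 22. Longest linear sequence: 18 steps (steps 3–11 and 14–22, from 2-methylcyclohexanone).

Steps most likely to fail:

Step 14. Closure of the second bond, between the fully substituted dienophile carbon and C4 next to the quaternary C5, may be too slow, so that thermal oligomerisation or early decarboxylation of the lactone takes over. The fallback sets out from 20. A Diels–Alder reaction with benzyl acrylate (toluene, 110 °C, same facial and regiochemical sense) should give the benzyl ester adduct F1, in which C3 is only tertiary. LiN(i-Pr)2 then acetone (THF, −78 °C) should add the hydroxy-isopropyl group at C3 from the enol ether side to give the β-hydroxy ester F2. Hydrogenolysis (H2, Pd/C) should give the β-hydroxy acid F3, and PhSO2Cl in pyridine closes the β-lactone, so the route is rejoined at 25.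

Step 8. The aldol addition to a carbonyl flanked by two quaternary carbons may stall, and retro-Michael loss of the 3-oxobutyl chain may compete under base. The fallback sets out from 14. After acid hydrolysis to 15, kinetic silylation of the methyl ketone (LiN(i-Pr)2, Me3SiCl, −78 °C) gives the trimethylsilyl enol ether F4. A TiCl4-promoted intramolecular Mukaiyama aldol addition (CH2Cl2, −78 °C) should give the ketol F5, and dehydration (SOCl2, pyridine; then DBU) returns the route at 16.

Step 6. C-alkylation of the zinc enolate by the benzylic bromide may be slow, so that protonation or O-alkylation wins and the 2,3-trans pattern is not installed cleanly. The fallback sets out from 3 and 10. Kornblum oxidation of 3 (NaHCO3, DMSO, 100 °C) gives 2,5-dimethoxy-3-methylbenzaldehyde F6. The conjugate addition to 10 is run alone and quenched to the 3-methyl ketone F7. Claisen–Schmidt condensation of F7 with F6 (KOH, EtOH) gives the E-arylidene ketone F8. Conjugate reduction with LiBH(s-Bu)3 (THF, −78 °C) generates the enolate 13 regiospecifically and MeI traps it anti to the C8 methyl, so the route is rejoined at 14.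

Further compounds
F1 | step 14 | benzyl ester adduct (bicyclo[2.2.2]octene silyl enol ether with the CO2Bn group at C3 syn to the enol ether bridge) | COc1cc(C)c(OC)c(C[C@]2(C)[C@H]3[C@@H]4C[C@@H](C(=O)OCc5ccccc5)[C@@H](C=C4O[Si](C)(C)C(C)(C)C)[C@]3(C)CC[C@@H]2C)c1
F2 | step 14 | β-hydroxy ester (C3 bearing CO2Bn and 2-hydroxypropan-2-yl, the latter syn to the enol ether bridge) | COc1cc(C)c(OC)c(C[C@]2(C)[C@H]3[C@@H]4C[C@@](C(=O)OCc5ccccc5)(C(C)(C)O)[C@@H](C=C4O[Si](C)(C)C(C)(C)C)[C@]3(C)CC[C@@H]2C)c1
F3 | step 14 | β-hydroxy acid | COc1cc(C)c(OC)c(C[C@]2(C)[C@H]3[C@@H]4C[C@@](C(=O)O)(C(C)(C)O)[C@@H](C=C4O[Si](C)(C)C(C)(C)C)[C@]3(C)CC[C@@H]2C)c1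
F4 | step 8 | trimethylsilyl enol ether of the methyl ketone of 15 | C=C(O[Si](C)(C)C)CC[C@]1(C)CC[C@H](C)[C@](C)(Cc2cc(OC)cc(C)c2OC)C1=O
F5 | step 8 | ketol (10α-hydroxy decalone, cis-fused) | COc1cc(C)c(OC)c(C[C@]2(C)[C@]3(O)CC(=O)CC[C@]3(C)CC[C@@H]2C)c1
F6 | step 6 | 2,5-dimethoxy-3-methylbenzaldehyde | COc1cc(C)c(OC)c(C=O)c1
F7 | step 6 | (3S,6S)-3,6-dimethyl-6-[2-(2-methyl-1,3-dioxolan-2-yl)ethyl]cyclohexan-1-one | CC1(CC[C@]2(C)CC[C@H](C)CC2=O)OCCO1
F8 | step 6 | (E)-2-arylidene ketone from F7 and F6 | CC1(CC[C@]2(C)CC[C@H](C)/C(=C\c3cc(OC)cc(C)c3OC)C2=O)OCCO1
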